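**Retrosynthetic overview**
- The ring A diol comes from trans-diaxial hydrolysis of the epoxide of a trisubstituted ring A alkene. That alkene comes from the enol triflate of a ring A ketone. The endo-OMe comes from exo-face hydride delivery to the norbornanone oxocarbenium ion.
- Ring B is closed by aldol condensation between the norbornanone CH2 and a ring A ketone. γ-Oxidation and reduction then set both ring-fusion CH centres under thermodynamic control.
- The norbornanone (rings C/D) comes from ring expansion of a cyclopropyl ketone: the CH2 moves from the α- to the α′-carbon. The cyclopropane is made by methylene transfer anti to the isopropyl group.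
- The C–Br centre and the quaternary methyl centre come from desymmetrising reduction of a 2,2-disubstituted cyclohexane-1,3-dione, followed by invertive bromination. The two halves are joined by 1,6-addition to 3-vinylcryptone.
- Order of ring formation: ring C (cryptone); ring A (bought as the dione); cyclopropane; ring D (norbornane bridge); ring B.

Assumption: the C1 donors (MeI, Me3S(O)I, MeZnCl, TMSOMe) are treated as reagents, and the carbon building blocks 1, 2, 5 and 8 as starting materials.

**Step 1**
Reactants: 1 3-methylbutanal; 2 but-3-en-2-one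
Product: 3 (S)-2-isopropyl-5-oxohexanal
Conditions: (S)-α,α-diphenylprolinol methyl ether (5 mol %), ethyl 3,4-dihydroxybenzoate (20 mol %), neat, 4 °C
Reagents that add atoms: none
Why: Enamine-catalysed asymmetric Michael addition; the (S)-catalyst shields one enamine face, so C–C bond formation sets the isopropyl-bearing centre as S.

**Step 2**
Reactants: 3 (S)-2-isopropyl-5-oxohexanal
Product: 4 (S)-4-isopropylcyclohex-2-en-1-one (cryptone)
Conditions: LiOH (aq, 0.1 M), i-PrOH/Et2O, 25 °C
Reagents that add atoms: none
Why: Intramolecular aldol condensation of the methyl ketone onto the aldehyde closes ring C; under this mild base the γ-stereocentre is not touched.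

**Step 3**
Reactants: 4 (S)-cryptone; 5 vinylmagnesium bromide
Product: 6 trans-4-isopropyl-1-(trimethylsilyloxy)-3-vinylcyclohexene
Conditions: CuBr·SMe2 (10 mol %), LiCl, TMSCl, THF, −40 °C
Reagents that add atoms: chlorotrimethylsilane, C[Si](C)(C)Cl
Why: Copper-catalysed conjugate addition with silyl trapping; vinyl enters anti to isopropyl and the enolate is fixed regiospecifically (the new centre is erased in step 4).

**Step 4**
Reactants: 6 trans-4-isopropyl-1-(trimethylsilyloxy)-3-vinylcyclohexene
Product: 7 (S)-4-isopropyl-3-vinylcyclohex-2-en-1-one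
Conditions: Pd(OAc)2 (10 mol %), O2 (1 atm), DMSO, 40 °C
Reagents that add atoms: none
Why: Saegusa–Ito dehydrosilylation; the divalent palladium enolate undergoes β-hydride elimination towards the vinyl-bearing carbon and O2 reoxidises zerovalent palladium, giving the cross-extended dienone.

**Step 5**
Reactants: 8 cyclohexane-1,3-dione
Product: 9 2-methylcyclohexane-1,3-dione
Conditions: MeI, NaOH (aq), dioxane, 65 °C
Reagents that add atoms: iodomethane, CI
Why: C-alkylation of the stabilised 1,3-dione enolate at C2; no stereocentre is formed.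

**Step 6**
Reactants: 7 (S)-4-isopropyl-3-vinylcyclohex-2-en-1-one; 9 2-methylcyclohexane-1,3-dione
Product: 10 2-{2-[(6S)-6-isopropyl-3-oxocyclohex-1-en-1-yl]ethyl}-2-methylcyclohexane-1,3-dione
Conditions: Et3N (10 mol %), MeOH, 40 °C
Reagents that add atoms: none
Why: Vinylogous (1,6-) Michael addition of the soft dione carbon to the terminal CH2 of the dienone; γ-protonation of the dienolate restores the conjugated enone, and the new quaternary carbon is still prochiral.

**Step 7**
Reactants: 10 triketone
Product: 11 2-methyl-2-{2-[5-isopropyl-2-oxobicyclo[4.1.0]heptan-6-yl]ethyl}cyclohexane-1,3-dione (cyclopropane CH2 anti to isopropyl)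
Conditions: Me3S(O)I, NaH, DMSO, 25 to 50 °C
Reagents that add atoms: trimethylsulfoxonium iodide, C[S+](C)(C)=O.[I-]
Why: Corey–Chaykovsky cyclopropanation; the sulfoxonium ylide adds reversibly to ketones but irreversibly 1,4 to the enone, anti to the neighbouring isopropyl group, which sets the ring C quaternary centre.

**Step 8**
Reactants: 11 cyclopropyl triketone
Product: 12 (2R,3R)-3-hydroxy-2-methyl-2-{2-[5-isopropyl-2-oxobicyclo[4.1.0]heptan-6-yl]ethyl}cyclohexan-1-one (OH trans to CH3)
Conditions: (S)-Me-CBS oxazaborolidine (20 mol %), catecholborane (1.1 equiv), toluene, −78 °C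
Reagents that add atoms: none
Why: Corey–Bakshi–Shibata reduction used as a desymmetrisation; the activated dione carbonyls react before the σ-conjugated cyclopropyl ketone, the (S)-catalyst gives the R carbinol, and hydride enters on the methyl side (anti to the long chain), so the quaternary centre and the carbinol centre are set together.

**Step 9**
Reactants: 12 hydroxy diketone
Product: 13 (2S,3S)-3-bromo-2-methyl-2-{2-[5-isopropyl-2-oxobicyclo[4.1.0]heptan-6-yl]ethyl}cyclohexan-1-one (Br cis to CH3)
Conditions: CBr4, PPh3, toluene, 60 °C
Reagents that add atoms: tetrabromomethane, BrC(Br)(Br)Br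
Why: Appel reaction; SN2 displacement of the oxyphosphonium group inverts the carbinol carbon on the still flexible monocyclic ring, and the quaternary α-carbon blocks β-elimination towards the ketone.

**Step 10**
Reactants: 13 bromo cyclopropyl diketone
Product: 15 5-endo-isopropylbicyclo[2.2.1]heptan-2-one carrying the 2-(3-bromo-2-methyl-1-oxocyclohex-2-yl)ethyl chain on bridgehead C4, via iodo ketone 14 (not isolated)
Conditions: MgI2 (20 mol %), Et3N (30 mol %), Et3N·HI (30 mol %), MeCN, 80 °C
Reagents that add atoms: none
Why: Proposed new method: MgI2-catalysed ring expansion of a bicyclo[4.1.0]heptan-2-one to a bicyclo[2.2.1]heptan-2-one – Mg2+ activates the ketone, iodide opens the unhindered cyclopropane CH2 by homoconjugate SN2 attack to give the γ-iodo enolate, the Et3N/Et3N·HI pair shuttles a proton so that the α- and α′-enolates equilibrate, re-closure at the α-carbon only regenerates 13 whereas 5-exo-tet C-alkylation at the α′-carbon is irreversible (about 10 kcal/mol less ring strain, and O-alkylation would need a bridgehead alkene) and releases iodide for turnover, so the CH2 held on the face anti to isopropyl moves from the α- to the α′-carbon, fixes the new bridgehead centre and leaves isopropyl endo; the closest known reaction types are the TMSI or MgI2 homoconjugate opening of cyclopropyl ketones and intramolecular ketone enolate alkylation.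

**Step 11**
Reactants: 15 norbornanone bromo ketone
Product: 16 tetracyclic bromo enone (ring B closed; tetrasubstituted C=C between norbornanone C3 and the ring A/B fusion carbon)
Conditions: p-TsOH·H2O (10 mol %), toluene, reflux, Dean–Stark
Reagents that add atoms: none
Why: Wieland–Miescher-type intramolecular aldol condensation; the norbornanone can enolise only at its CH2 (the other α-carbon is a bridgehead) and only six-ring closure is possible, so no new stereocentre is created.

**Step 12**
Reactants: 16 tetracyclic bromo enone
Product: 17 tetracyclic bromo ene-dione (new ring A ketone next to the C=C)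
Conditions: Rh2(cap)4 (cap = caprolactamate, 1 mol %), t-BuOOH (70 % aq, 5 equiv), CH2Cl2, 25 °C
Reagents that add atoms: tert-butyl hydroperoxide, CC(C)(C)OO
Why: Dirhodium-catalysed allylic (γ-) oxidation; the enone has only one allylic CH2, because the other allylic carbons are quaternary.

**Step 13**
Reactants: 17 ene-dione
Product: 18 tetracyclic bromo 1,4-diketone (trans A/B fusion; ring A carbon exo on the norbornanone)
Conditions: Zn dust, AcOH, 40 °C
Reagents that add atoms: none
Why: Two-electron reduction of the ene-dione; both new CH centres are α to a ketone and equilibrate in the acid to the most stable array, because the epimer at the A/B fusion would place the ring A carbonyl carbon 1,3-diaxial to the CH2 bridge and the other epimer would push ring A against the endo isopropyl group.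

**Step 14**
Reactants: 18 bromo 1,4-diketone
Product: 19 ring A enol triflate of 18
Conditions: KHMDS (1.05 equiv), PhNTf2, THF, −78 °C
Reagents that add atoms: N-phenylbis(trifluoromethanesulfonimide), O=S(=O)(N(c1ccccc1)S(=O)(=O)C(F)(F)F)C(F)(F)F
Why: Kinetic enolate triflation; the only α-CH2 in the molecule lies in ring A, the other α-positions being tertiary or bridgehead, so a single regioisomer forms.

**Step 15**
Reactants: 19 keto enol triflate
Product: 20 endo-methyl ether enol triflate
Conditions: TMSOMe, Et3SiH, TMSOTf (20 mol %), CH2Cl2, −78 to −30 °C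
Reagents that add atoms: methoxytrimethylsilane, CO[Si](C)(C)C
Why: Reductive etherification; the methyl oxocarbenium ion of the norbornanone accepts hydride from the exo face, so OMe ends up endo, and the enol triflate is inert to acid and silane.

**Step 16**
Reactants: 20 endo-methyl ether enol triflate
Product: 21 bromo alkene (ring A trisubstituted C=C bearing CH3)
Conditions: MeZnCl, Pd(PPh3)4 (5 mol %), THF, 25 °C
Reagents that add atoms: methylzinc chloride, C[Zn]Cl
Why: Negishi coupling; zerovalent palladium inserts into the alkenyl triflate but not into the unactivated secondary bromide, and no stereocentre is affected.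

**Step 17**
Reactants: 21 bromo alkene
Product: 23 target CNP0130529.1, via beta-epoxide 22 (not isolated)
Conditions: mCPBA, CH2Cl2, 0 °C; then THF–H2O, HClO4 (cat.), 25 °C
Reagents that add atoms: 3-chloroperoxybenzoic acid, O=C(OO)c1cccc(Cl)c1; water, O
Why: Prilezhaev epoxidation on the face opposite the axial angular methyl, then acid-catalysed Fürst–Plattner opening; water attacks the tertiary carbon with inversion and gives the trans-diaxial diol (tertiary OH syn to the angular CH3, secondary OH anti), and the minor epoxide would give the same diol.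

**Compound list**
1 | 3-methylbutanal | CC(C)CC=O | starting material
2 | but-3-en-2-one | CC(=O)C=C | starting material
3 | (S)-2-isopropyl-5-oxohexanal | CC(=O)CC[C@@H](C(C)C)C=O | intermediate
4 | (S)-4-isopropylcyclohex-2-en-1-one | O=C1CC[C@@H](C(C)C)C=C1 | intermediate
5 | vinylmagnesium bromide | C=C[Mg]Br | starting material
6 | trans-4-isopropyl-1-(trimethylsilyloxy)-3-vinylcyclohexene | C[Si](C)(C)OC1=C[C@@H](C=C)[C@H](C(C)C)CC1 | intermediate
7 | (S)-4-isopropyl-3-vinylcyclohex-2-en-1-one | O=C1CC[C@@H](C(C)C)C(C=C)=C1 | intermediate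
8 | cyclohexane-1,3-dione | O=C1CCCC(=O)C1 | starting material
9 | 2-methylcyclohexane-1,3-dione | CC1C(=O)CCCC1=O | intermediate
10 | enone triketone | O=C1CC[C@@H](C(C)C)C(CCC2(C)C(=O)CCCC2=O)=C1 | intermediate
11 | cyclopropyl triketone | O=C1CC[C@@H](C(C)C)[C@]2(CCC3(C)C(=O)CCCC3=O)C[C@H]12 | intermediate
12 | hydroxy diketone (OH trans to CH3) | O=C1CC[C@@H](C(C)C)[C@]2(CC[C@@]3(C)C(=O)CCC[C@H]3O)C[C@H]12 | intermediate
13 | bromo cyclopropyl diketone (Br cis to CH3) | O=C1CC[C@@H](C(C)C)[C@]2(CC[C@@]3(C)C(=O)CCC[C@@H]3Br)C[C@H]12 | intermediate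
14 | γ-iodo ketone (3-iodomethyl cyclohexanone) | O=C1CC[C@@H](C(C)C)[C@](C1)(CC[C@@]3(C)C(=O)CCC[C@@H]3Br)CI | intermediate (not isolated)
15 | norbornanone bromo ketone | O=C1[C@H]2C[C@@H](C(C)C)[C@](C1)(CC[C@@]3(C)C(=O)CCC[C@@H]3Br)C2 | intermediate
16 | tetracyclic bromo enone | O=C1[C@H]2C[C@@H](C(C)C)[C@]3(CC[C@@]4(C)C(=C13)CCC[C@@H]4Br)C2 | intermediate
17 | tetracyclic bromo ene-dione | O=C1[C@H]2C[C@@H](C(C)C)[C@]3(CC[C@@]4(C)C(=C13)C(=O)CC[C@@H]4Br)C2 | intermediate
18 | tetracyclic bromo 1,4-diketone | O=C1[C@H]2C[C@@H](C(C)C)[C@]3(CC[C@@]4(C)[C@H]([C@H]13)C(=O)CC[C@@H]4Br)C2 | intermediate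
19 | keto enol triflate | O=C1[C@H]2C[C@@H](C(C)C)[C@]3(CC[C@@]4(C)[C@H]([C@H]13)C(OS(=O)(=O)C(F)(F)F)=CC[C@@H]4Br)C2 | intermediate
20 | endo-methyl ether enol triflate | CO[C@H]1[C@H]2C[C@@H](C(C)C)[C@]3(CC[C@@]4(C)[C@H]([C@H]13)C(OS(=O)(=O)C(F)(F)F)=CC[C@@H]4Br)C2 | intermediate
21 | bromo alkene | CO[C@H]1[C@H]2C[C@@H](C(C)C)[C@]3(CC[C@@]4(C)[C@H]([C@H]13)C(C)=CC[C@@H]4Br)C2 | intermediate
22 | beta-epoxide | CO[C@H]1[C@H]2C[C@@H](C(C)C)[C@]3(CC[C@@]4(C)[C@H]([C@H]13)[C@@]5(C)O[C@H]5C[C@@H]4Br)C2 | intermediate (not isolated)
23 | CNP0130529.1 | CO[C@H]1[C@H]2C[C@@H](C(C)C)[C@]3(CC[C@@]4(C)[C@H]([C@H]13)[C@](C)(O)[C@@H](O)C[C@@H]4Br)C2 | target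

**Step count**
Total steps: 17. Longest linear sequence: 16 (steps 1–4 and 6–17); step 5 is a one-step side branch.

**Steps most likely to fail**

*Step 10 (new ring expansion).*
- Risk: the neopentyl alkylation may be too slow, so that only 13 is recovered.
- Fallback (known chemistry): it sets out from 13.
- TMSI (CH2Cl2, −78 °C) opens the cyclopropyl ketone to the γ-iodo silyl enol ether F1.
- TiCl4 then triggers an intramolecular Mukaiyama aldol addition onto the ring A ketone, giving the iodo β-hydroxy ketone F2.
- KOt-Bu in t-BuOH/THF first eliminates water (E1cB). This removes the only α-hydrogen that could re-close the cyclopropane.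
- The cross-conjugated α′-enolate then closes the CH2 bridge by intramolecular alkylation. The sequence rejoins the route at 16.

*Step 9 (invertive bromination next to a quaternary carbon).*
- Risk: elimination may win over substitution.
- Fallback: it sets out from 12 and postpones the substitution.
- The free alcohol is taken through the conditions of steps 10 and 11, to the hydroxy norbornanone F3 and then the hydroxy enone F4.
- In F4 the alcohol is locked axial on a rigid octalin, so CBr4/PPh3 displaces it to the equatorial bromide. This rejoins the route at 16.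

*Step 12 (γ-oxidation).*
- Risk: low conversion or over-oxidation.
- Fallback: it sets out from 16.
- TBSOTf/Et3N gives the silyl dienol ether F5.
- mCPBA (vinylogous Rubottom oxidation) gives the γ-hydroxy enone F6.
- Dess–Martin periodinane oxidises F6, and the sequence rejoins the route at 17.

**Further compounds**
F1 | step 10 | γ-iodo silyl enol ether | C[Si](C)(C)OC=1CC[C@@H](C(C)C)[C@](C=1)(CC[C@@]4(C)C(=O)CCC[C@@H]4Br)CI
F2 | step 10 | iodo β-hydroxy ketone | O=C1CC[C@@H](C(C)C)[C@@]3(CI)CC[C@@]4(C)[C@](O)([C@H]13)CCC[C@@H]4Br
F3 | step 9 | hydroxy norbornanone | O=C1[C@H]2C[C@@H](C(C)C)[C@](C1)(CC[C@@]3(C)C(=O)CCC[C@H]3O)C2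
F4 | step 9 | hydroxy enone | O=C1[C@H]2C[C@@H](C(C)C)[C@]3(CC[C@@]4(C)C(=C13)CCC[C@H]4O)C2
F5 | step 12 | silyl dienol ether | CC(C)(C)[Si](C)(C)OC=1[C@H]2C[C@@H](C(C)C)[C@]3(CC[C@@]4(C)C(C=13)=CCC[C@@H]4Br)C2
F6 | step 12 | γ-hydroxy enone | O=C1[C@H]2C[C@@H](C(C)C)[C@]3(CC[C@@]4(C)C(=C13)[C@@H](O)CC[C@@H]4Br)C2
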